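**Strategy.** Ring B of the target (a 1-tetralone) is cut at two bonds: aryl carbon C-8a to the quaternary carbon C-1, and the methylene C-3 to the ketone carbon C-4. The key step exploits the ortho relationship of C-4 and C-1 on ring C, which makes them a masked phthalide: an ortho-ester aryl Grignard adds to a chiral γ-keto ester, the alkoxide lactonizes, and a Dieckmann-type ring expansion of this temporary lactone closes ring B in one operation. The benzylic carbinol is later converted to a planar radical that adds to methyl acrylate anti to the isopropenyl group, setting the quaternary centre; the hydroquinone is unveiled last.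

Key step: step 9

Assumption: one enantiomer of BINAP is taken to deliver the 3S adduct in step 7; which one is to be established on the first run.

Step 1
Reactants: 1 1,2,4-trimethoxybenzene
Product: 3 2-(2,3,6-trimethoxyphenyl)propan-2-ol, via aryllithium 2 (not isolated)
Conditions: n-BuLi, THF, 0 °C; acetone, −78 °C → rt; then H2O
Reagents that add atoms: acetone, CC(C)=O
Why: Directed ortho-metalation of 1 should occur at the ring position flanked by two methoxy groups, and the aryllithium then adds 1,2 to acetone.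

Step 2
Reactants: 3 2-(2,3,6-trimethoxyphenyl)propan-2-ol
Product: 4 1,2,4-trimethoxy-3-(propan-2-yl)benzene
Conditions: Et3SiH, CF3CO2H, CH2Cl2, 0 °C → rt
Reagents that add atoms: none
Why: Ionic hydrogenation, in which the tertiary benzylic alcohol ionizes to a cation stabilized by two ortho methoxy groups and is reduced by hydride transfer from Et3SiH.

Step 3
Reactants: 4 1,2,4-trimethoxy-3-(propan-2-yl)benzene
Product: 5 1-bromo-2,4,5-trimethoxy-3-(propan-2-yl)benzene
Conditions: NBS, MeCN, 0 °C → rt
Reagents that add atoms: N-bromosuccinimide, O=C1CCC(=O)N1Br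
Why: Electrophilic aromatic bromination should go to the free position that is ortho to one methoxy group and para to another, as in the parent trimethoxybenzene.

Step 4
Reactants: 5 1-bromo-2,4,5-trimethoxy-3-(propan-2-yl)benzene
Product: 7 methyl 2,4,5-trimethoxy-3-(propan-2-yl)benzoate, via aryllithium 6 (not isolated)
Conditions: n-BuLi, THF, −78 °C; cannulate into excess ClCO2Me, −78 °C → rt
Reagents that add atoms: methyl chloroformate, COC(=O)Cl
Why: Bromine–lithium exchange followed by acylation of the aryllithium (inverse addition to suppress double addition) installs the carbon that becomes the ring ketone.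

Step 5
Reactants: 7 methyl 2,4,5-trimethoxy-3-(propan-2-yl)benzoate
Product: 8 methyl 2-bromo-3,4,6-trimethoxy-5-(propan-2-yl)benzoate
Conditions: NBS, CF3CO2H (cat.), MeCN, rt
Reagents that add atoms: N-bromosuccinimide, O=C1CCC(=O)N1Br
Why: Electrophilic bromination of the only remaining ring position, activated by the ortho methoxy and para isopropyl groups, provides the handle for the later halogen–magnesium exchange.

Step 6
Reactants: 9 (2E)-4-methoxy-4-oxobut-2-enoic acid
Product: 11 methyl (2E)-4-[methoxy(methyl)amino]-4-oxobut-2-enoate, via acid chloride 10 (not isolated)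
Conditions: (COCl)2, DMF (cat.), CH2Cl2, 0 °C → rt, concentrate; MeNH(OMe)·HCl, K2CO3, CH2Cl2/H2O, 0 °C
Reagents that add atoms: N,O-dimethylhydroxylamine hydrochloride, CNOC.Cl
Why: Acid chloride formation and Schotten–Baumann amidation should give the Weinreb amide while the E alkene and the methyl ester stay untouched.

Step 7
Reactants: 11 methyl (2E)-4-[methoxy(methyl)amino]-4-oxobut-2-enoate
Product: 12 methyl (3S)-3-[methoxy(methyl)carbamoyl]-4-methylpent-4-enoate
Conditions: isopropenylboronic acid pinacol ester, [Rh(OH)(binap)]2 (cat., the enantiomer that gives the 3S adduct), 1,4-dioxane/H2O, 40 °C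
Reagents that add atoms: 4,4,5,5-tetramethyl-2-(prop-1-en-2-yl)-1,3,2-dioxaborolane, C=C(C)B1OC(C)(C)C(C)(C)O1
Why: Rhodium-catalysed asymmetric 1,4-addition (Hayashi–Miyaura reaction) should place the alkenyl group on the alkene carbon β to the more activating ester and α to the amide, the BINAP ligand setting the new stereocentre as S by face-selective carbometalation.

Step 8
Reactants: 12 methyl (3S)-3-[methoxy(methyl)carbamoyl]-4-methylpent-4-enoate
Product: 13 methyl (3S)-3-acetyl-4-methylpent-4-enoate
Conditions: MeMgBr (1.1 equiv), THF, −78 °C; aq. NH4Cl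
Reagents that add atoms: methylmagnesium bromide, C[Mg]Br
Why: Weinreb ketone synthesis, in which MeMgBr adds once to the amide to form a stable magnesium chelate that releases the methyl ketone on work-up, at −78 °C faster than attack on the ester or deprotonation at the stereocentre.

Step 9
Reactants: 8 methyl 2-bromo-3,4,6-trimethoxy-5-(propan-2-yl)benzoate, 13 methyl (3S)-3-acetyl-4-methylpent-4-enoate
Product: 16 methyl (3S)-4-hydroxy-5,6,8-trimethoxy-4-methyl-1-oxo-7-(propan-2-yl)-3-(prop-1-en-2-yl)-1,2,3,4-tetrahydronaphthalene-2-carboxylate, via aryl Grignard 14 (not isolated), via phthalide 15 (not isolated)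
Conditions: i-PrMgCl·LiCl, THF, −20 °C; LaCl3·2LiCl then 13, −40 → 0 °C; LiN(SiMe3)2, 0 °C → rt; aq. NH4Cl
Reagents that add atoms: none
Why: Bromine–magnesium exchange gives aryl Grignard 14, which adds to the ketone of 13 and so forms the aryl–carbinol carbon bond; the magnesium alkoxide then closes onto the ortho ester (5-exo-trig acyl substitution) to give the temporary phthalide 15. LiN(SiMe3)2 generates the side-chain ester enolate, which attacks the lactone carbonyl in a 6-exo-trig Dieckmann closure and expels the benzylic alkoxide, forming the CH–C(=O) bond and ring B. The closest known reactions are the addition of ortho-alkoxycarbonyl aryl Grignard reagents to ketones, which gives phthalides directly, and the lactone-opening Dieckmann stage of the Hauser–Kraus annulation. The carbinol stereocentre forms without control, which is harmless because step 11 erases it, while the 3S centre of 13 is only carried through. The step needs addition to the ketone rather than to the ester or enolization of the α-branched ketone, which LaCl3·2LiCl and low temperature should secure, and formation of the stabilized β-keto ester enolate drives the lactone opening.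

Step 10
Reactants: 16 methyl (3S)-4-hydroxy-5,6,8-trimethoxy-4-methyl-1-oxo-7-(propan-2-yl)-3-(prop-1-en-2-yl)-1,2,3,4-tetrahydronaphthalene-2-carboxylate
Product: 17 (3S)-4-hydroxy-5,6,8-trimethoxy-4-methyl-7-(propan-2-yl)-3-(prop-1-en-2-yl)-3,4-dihydronaphthalen-1(2H)-one
Conditions: LiCl, H2O, DMSO, 130 °C
Reagents that add atoms: none
Why: Krapcho dealkoxycarbonylation, in which chloride demethylates the β-keto ester by SN2 attack and the carboxylate loses CO2 under neutral conditions that should spare the acid-sensitive tertiary benzylic alcohol.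

Step 11
Reactants: 17 (3S)-4-hydroxy-5,6,8-trimethoxy-4-methyl-7-(propan-2-yl)-3-(prop-1-en-2-yl)-3,4-dihydronaphthalen-1(2H)-one
Product: 19 methyl 3-[(1S,2S)-5,7,8-trimethoxy-1-methyl-4-oxo-6-(propan-2-yl)-2-(prop-1-en-2-yl)-1,2,3,4-tetrahydronaphthalen-1-yl]propanoate, via alkoxybenzoxazoline 18 (not isolated)
Conditions: 5,7-di-tert-butyl-3-phenyl-1,3-benzoxazol-3-ium tetrafluoroborate, pyridine, t-BuOMe, rt; then methyl acrylate, Ir[dF(CF3)ppy]2(dtbbpy)PF6 (cat.), DMSO, blue light, rt
Reagents that add atoms: methyl acrylate, C=CC(=O)OC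
Why: Deoxygenative Giese reaction, in which the alcohol condenses with the benzoxazolium salt to 18, photoredox oxidation and β-scission give a planar tertiary benzylic radical, and this adds to methyl acrylate on the face anti to the neighbouring pseudoaxial isopropenyl group, so that both carbinol epimers should converge on the 1S quaternary centre with the propanoate chain trans to the isopropenyl group.

Step 12
Reactants: 19 methyl 3-[(1S,2S)-5,7,8-trimethoxy-1-methyl-4-oxo-6-(propan-2-yl)-2-(prop-1-en-2-yl)-1,2,3,4-tetrahydronaphthalen-1-yl]propanoate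
Product: 20 3-[(1S,2S)-5,7,8-trimethoxy-1-methyl-4-oxo-6-(propan-2-yl)-2-(prop-1-en-2-yl)-1,2,3,4-tetrahydronaphthalen-1-yl]propanoic acid
Conditions: LiOH, THF/H2O, rt; then 1 M HCl
Reagents that add atoms: lithium hydroxide, [Li+].[OH-]
Why: Saponification of the unhindered methyl ester, to which the hindered aryl ketone, the alkene and both stereocentres (neither α to a carbonyl) should be inert.

Step 13
Reactants: 20 3-[(1S,2S)-5,7,8-trimethoxy-1-methyl-4-oxo-6-(propan-2-yl)-2-(prop-1-en-2-yl)-1,2,3,4-tetrahydronaphthalen-1-yl]propanoic acid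
Product: 22 3-[(1S,2S)-5,8-dihydroxy-7-methoxy-1-methyl-4-oxo-6-(propan-2-yl)-2-(prop-1-en-2-yl)-1,2,3,4-tetrahydronaphthalen-1-yl]propanoic acid, via quinone 21 (not isolated)
Conditions: (NH4)2Ce(NO3)6, MeCN/H2O, 0 °C; then Na2S2O4, EtOAc/H2O, rt
Reagents that add atoms: water, O
Why: Oxidative demethylation of the para-dimethoxy pair should give the methoxy-para-quinone 21, the third methoxy group surviving as a vinylogous ester, and dithionite reduction then gives the hydroquinone of the target.

**Compound list**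

1 | 1,2,4-trimethoxybenzene | COc1ccc(OC)c(OC)c1 | starting material
2 | (2,3,6-trimethoxyphenyl)lithium | COc1ccc(OC)c([Li])c1OC | intermediate
3 | 2-(2,3,6-trimethoxyphenyl)propan-2-ol | COc1ccc(OC)c(C(C)(C)O)c1OC | intermediate
4 | 1,2,4-trimethoxy-3-(propan-2-yl)benzene | COc1ccc(OC)c(C(C)C)c1OC | intermediate
5 | 1-bromo-2,4,5-trimethoxy-3-(propan-2-yl)benzene | COc1cc(Br)c(OC)c(C(C)C)c1OC | intermediate
6 | [2,4,5-trimethoxy-3-(propan-2-yl)phenyl]lithium | COc1cc([Li])c(OC)c(C(C)C)c1OC | intermediate
7 | methyl 2,4,5-trimethoxy-3-(propan-2-yl)benzoate | COC(=O)c1cc(OC)c(OC)c(C(C)C)c1OC | intermediate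
8 | methyl 2-bromo-3,4,6-trimethoxy-5-(propan-2-yl)benzoate | COC(=O)c1c(Br)c(OC)c(OC)c(C(C)C)c1OC | intermediate
9 | (2E)-4-methoxy-4-oxobut-2-enoic acid (monomethyl fumarate) | COC(=O)/C=C/C(=O)O | starting material
10 | methyl (2E)-4-chloro-4-oxobut-2-enoate | COC(=O)/C=C/C(=O)Cl | intermediate
11 | methyl (2E)-4-[methoxy(methyl)amino]-4-oxobut-2-enoate | COC(=O)/C=C/C(=O)N(C)OC | intermediate
12 | methyl (3S)-3-[methoxy(methyl)carbamoyl]-4-methylpent-4-enoate | C=C(C)[C@@H](C(=O)N(C)OC)CC(=O)OC | intermediate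
13 | methyl (3S)-3-acetyl-4-methylpent-4-enoate | C=C(C)[C@@H](C(C)=O)CC(=O)OC | intermediate
14 | [2-(methoxycarbonyl)-3,5,6-trimethoxy-4-(propan-2-yl)phenyl]magnesium chloride (LiCl complex) | COC(=O)c1c([Mg]Cl)c(OC)c(OC)c(C(C)C)c1OC | intermediate
15 | methyl (3S)-4-methyl-3-[4,6,7-trimethoxy-1-methyl-3-oxo-5-(propan-2-yl)-1,3-dihydro-2-benzofuran-1-yl]pent-4-enoate (both epimers at the lactone carbon) | C=C(C)[C@@H](C1(C)OC(=O)c2c(OC)c(C(C)C)c(OC)c(OC)c21)CC(=O)OC | intermediate
16 | methyl (3S)-4-hydroxy-5,6,8-trimethoxy-4-methyl-1-oxo-7-(propan-2-yl)-3-(prop-1-en-2-yl)-1,2,3,4-tetrahydronaphthalene-2-carboxylate (both epimers at C-4; C-2 enolizable) | C=C(C)[C@@H]1C(C(=O)OC)C(=O)c2c(OC)c(C(C)C)c(OC)c(OC)c2C1(C)O | intermediate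
17 | (3S)-4-hydroxy-5,6,8-trimethoxy-4-methyl-7-(propan-2-yl)-3-(prop-1-en-2-yl)-3,4-dihydronaphthalen-1(2H)-one (both epimers at C-4) | C=C(C)[C@@H]1CC(=O)c2c(OC)c(C(C)C)c(OC)c(OC)c2C1(C)O | intermediate
18 | (3S)-4-[(5,7-di-tert-butyl-3-phenyl-2,3-dihydro-1,3-benzoxazol-2-yl)oxy]-5,6,8-trimethoxy-4-methyl-7-(propan-2-yl)-3-(prop-1-en-2-yl)-3,4-dihydronaphthalen-1(2H)-one | C=C(C)[C@@H]1CC(=O)c2c(OC)c(C(C)C)c(OC)c(OC)c2C1(C)OC1Oc2c(C(C)(C)C)cc(C(C)(C)C)cc2N1c1ccccc1 | intermediate
19 | methyl 3-[(1S,2S)-5,7,8-trimethoxy-1-methyl-4-oxo-6-(propan-2-yl)-2-(prop-1-en-2-yl)-1,2,3,4-tetrahydronaphthalen-1-yl]propanoate | C=C(C)[C@@H]1CC(=O)c2c(OC)c(C(C)C)c(OC)c(OC)c2[C@@]1(C)CCC(=O)OC | intermediate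
20 | 3-[(1S,2S)-5,7,8-trimethoxy-1-methyl-4-oxo-6-(propan-2-yl)-2-(prop-1-en-2-yl)-1,2,3,4-tetrahydronaphthalen-1-yl]propanoic acid | C=C(C)[C@@H]1CC(=O)c2c(OC)c(C(C)C)c(OC)c(OC)c2[C@@]1(C)CCC(=O)O | intermediate
21 | 3-[(1S,2S)-7-methoxy-1-methyl-4,5,8-trioxo-6-(propan-2-yl)-2-(prop-1-en-2-yl)-1,2,3,4,5,8-hexahydronaphthalen-1-yl]propanoic acid | C=C(C)[C@@H]1CC(=O)C2=C(C(=O)C(OC)=C(C(C)C)C2=O)[C@@]1(C)CCC(=O)O | intermediate
22 | 3-[(1S,2S)-5,8-dihydroxy-7-methoxy-1-methyl-4-oxo-6-(propan-2-yl)-2-(prop-1-en-2-yl)-1,2,3,4-tetrahydronaphthalen-1-yl]propanoic acid (CNP0249049.1) | C=C(C)[C@@H]1CC(=O)c2c(O)c(C(C)C)c(OC)c(O)c2[C@@]1(C)CCC(=O)O | target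

**Step count.** 13 steps in total; the longest linear sequence is 10 steps (steps 1–5 and 9–13).

**Steps most likely to fail**

Step 9 (key step). The hindered aryl Grignard may deprotonate the α-branched ketone instead of adding to it, which would cost material and erode the stereocentre, or the acyl transfer may stall at the lactone stage. The fallback sets out from 5 and 13 and comes back to the route at 17. Bromide 5 would be deprotonated at its only ring hydrogen (between Br and OMe) with lithium 2,2,6,6-tetramethylpiperidide at −78 °C, transmetalated with CeCl3 and added to 13. The alkoxide should close onto the side-chain ester to give the bromo lactone (4S)-5-[2-bromo-3,5,6-trimethoxy-4-(propan-2-yl)phenyl]-5-methyl-4-(prop-1-en-2-yl)oxolan-2-one F1. Palladium-catalysed methoxycarbonylation (Pd(OAc)2, 1,3-bis(diphenylphosphino)propane, CO, MeOH, Et3N) would then bring in the ketone carbon, giving methyl 3,4,6-trimethoxy-2-[(3S)-2-methyl-5-oxo-3-(prop-1-en-2-yl)oxolan-2-yl]-5-(propan-2-yl)benzoate F2. LiN(SiMe3)2 should effect Dieckmann closure of the lactone enolate onto the aryl ester to the bridged β-keto lactone F3. Hydrolysis and decarboxylation of F3 (aq. LiOH, then mild acid) would give 17.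

Step 11. The hindered tertiary alcohol may condense slowly with the benzoxazolium salt, and the congested benzylic radical may be reduced or dimerize instead of adding to the acrylate. The fallback sets out from 17 and comes back at 20. Ionization of 17 with BF3·OEt2 in the presence of allyltrimethylsilane (CH2Cl2, −78 °C, Hosomi–Sakurai-type allylation of the benzylic cation, again anti to the isopropenyl group) should give (3S,4S)-5,6,8-trimethoxy-4-methyl-7-(propan-2-yl)-4-(prop-2-en-1-yl)-3-(prop-1-en-2-yl)-3,4-dihydronaphthalen-1(2H)-one F4. Hydroboration of the monosubstituted alkene with 9-borabicyclo[3.3.1]nonane and oxidation with H2O2/NaOH would give (3S,4S)-4-(3-hydroxypropyl)-5,6,8-trimethoxy-4-methyl-7-(propan-2-yl)-3-(prop-1-en-2-yl)-3,4-dihydronaphthalen-1(2H)-one F5. Oxidation of F5 (2,2,6,6-tetramethylpiperidin-1-oxyl, PhI(OAc)2, MeCN/H2O) would give acid 20.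

Step 7. Protodeboronation of the alkenyl boronate, low regio- or enantioselectivity, or base-induced migration of the double bond into conjugation may intervene. The fallback sets out from 11 and comes back at 12 by resolution instead of asymmetric catalysis. Copper-catalysed addition of isopropenylmagnesium bromide (CuBr·SMe2 cat., Me3SiCl, THF, −78 °C) should give racemic methyl 3-[methoxy(methyl)carbamoyl]-4-methylpent-4-enoate F6. LiOH hydrolysis of the methyl ester would give racemic 3-[methoxy(methyl)carbamoyl]-4-methylpent-4-enoic acid F7. Crystallization of its 1-phenylethylammonium salt (one antipode of the amine, chosen for the 3S acid) and acidification would give (3S)-3-[methoxy(methyl)carbamoyl]-4-methylpent-4-enoic acid F8, which Me3SiCHN2 in MeOH would re-esterify to 12.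

Further compounds
F1 | step 9 | (4S)-5-[2-bromo-3,5,6-trimethoxy-4-(propan-2-yl)phenyl]-5-methyl-4-(prop-1-en-2-yl)oxolan-2-one | C=C(C)[C@@H]1CC(=O)OC1(C)c1c(Br)c(OC)c(C(C)C)c(OC)c1OC
F2 | step 9 | methyl 3,4,6-trimethoxy-2-[(3S)-2-methyl-5-oxo-3-(prop-1-en-2-yl)oxolan-2-yl]-5-(propan-2-yl)benzoate | C=C(C)[C@@H]1CC(=O)OC1(C)c1c(C(=O)OC)c(OC)c(C(C)C)c(OC)c1OC
F3 | step 9 | (3S)-5,6,8-trimethoxy-4-methyl-1-oxo-7-(propan-2-yl)-3-(prop-1-en-2-yl)-1,2,3,4-tetrahydronaphthalene-2,4-carbolactone (bridged β-keto lactone) | C=C(C)[C@@H]1C2C(=O)OC1(C)c1c(OC)c(OC)c(C(C)C)c(OC)c1C2=O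
F4 | step 11 | (3S,4S)-5,6,8-trimethoxy-4-methyl-7-(propan-2-yl)-4-(prop-2-en-1-yl)-3-(prop-1-en-2-yl)-3,4-dihydronaphthalen-1(2H)-one | C=C(C)[C@@H]1CC(=O)c2c(OC)c(C(C)C)c(OC)c(OC)c2[C@@]1(C)CC=C
F5 | step 11 | (3S,4S)-4-(3-hydroxypropyl)-5,6,8-trimethoxy-4-methyl-7-(propan-2-yl)-3-(prop-1-en-2-yl)-3,4-dihydronaphthalen-1(2H)-one | C=C(C)[C@@H]1CC(=O)c2c(OC)c(C(C)C)c(OC)c(OC)c2[C@@]1(C)CCCO
F6 | step 7 | methyl 3-[methoxy(methyl)carbamoyl]-4-methylpent-4-enoate (racemic) | C=C(C)C(C(=O)N(C)OC)CC(=O)OC
F7 | step 7 | 3-[methoxy(methyl)carbamoyl]-4-methylpent-4-enoic acid (racemic) | C=C(C)C(C(=O)N(C)OC)CC(=O)O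
F8 | step 7 | (3S)-3-[methoxy(methyl)carbamoyl]-4-methylpent-4-enoic acid | C=C(C)[C@@H](C(=O)N(C)OC)CC(=O)O
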